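Numbering used throughout: chroman atoms O1, C2, C3, C4, C4a, C5–C8, C8a; chain carbons 1–6 counted from ring A (chain C3 carries the methyl group, the double bond is chain C3=C4, chain C6 is bonded to C2); ring A atoms C1' (chain-bearing CH), C2' (gem-dimethyl), C3' (carbinol), C4', C5', C6' (methylidene). Compound numbers are those of the steps and the compound list below.

## Analysis of the target

The target 36 is a 2,8-dimethylchroman-6-ol whose C2 carries a six-carbon chain with one E-configured trisubstituted double bond (chain C3=C4). The chain ends in a monocyclic ring A that bears a gem-dimethyl group (C2'), a secondary hydroxyl (C3') and an exocyclic methylidene (C6'). There are three stereocentres. C2 is S and fully substituted (methyl, O1, C3, chain C6). C1' and C3' are both R, which places the hydroxyl and the side chain trans to each other across the gem-dimethyl carbon. C2 lies seven bonds from C1', so the two stereochemical domains cannot control each other and each has to be set on its own. The sensitive groups are the electron-rich, easily oxidised chromanol, the exocyclic alkene (which moves into the ring under acid), the E alkene, and the tertiary alkyl aryl ether at C2, which loses its configuration if the C2–O bond ionises. The hard part is C2: its four substituents are a methyl group, an oxygen and two CH2CH2 arms that differ only at a distance, so an addition to a ketone cannot tell them apart. The strategy rests on one feature. C2, its two-carbon arm (C3, C4) and its three-carbon arm (chain C6, C5, C4) are six carbons that become a cyclohexene once C4 and chain C4 are joined by a double bond. O1 is then replaced by a carbon substituent that can later be exchanged for oxygen with retention.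

## Retrosynthetic reasoning

Target 36 to bis-silyl ether 35. Both hydroxyls are unmasked together at the end with fluoride. A phenol methyl ether was avoided because its cleavage would need conditions that threaten the exocyclic alkene and the free chromanol.

35 to bromoarene 34. The O1–C8a bond is cut. The alternative cut, O1–C2, would need a substitution at a tertiary stereocentre. With the chosen cut the C2–O bond is never touched, so the configuration of C2 cannot erode. The forward step is an intramolecular palladium-catalysed etherification of a tertiary alcohol with an aryl bromide.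

34 to alkyl iodide 27 and dihaloarene 31. The C4–C4a bond is cut as an sp3–sp2 cross-coupling. The iodine of 31 marks C4a and the bromine marks C8a, so the coupling has to distinguish the two halogens. Compound 31 is traced to aminophenol 28 through 29 and 30; the amino group directs the iodination and is then itself exchanged for bromine.

27 to diol 25 to acetonide 24. The iodide comes from the primary hydroxyl of a 1,3-diol (through iodo alcohol 26). That diol has been carried as a six-membered acetonide, which protects the tertiary hydroxyl and the C4 oxygen together while the chain is built.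

24 to sulfone 21 and allylic bromide 13. The bond between chain C1 and chain C2 is cut. It is the only chain bond with a carbon that can carry a sulfonyl-stabilised anion on one side (next to ring A) and an allylic electrophile on the other. The E alkene stays intact inside 13 and both ring A stereocentres arrive finished in 21. The forward reaction is a sulfone alkylation (to 23) followed by reductive removal of sulfur.

13 to aldehyde 10. The chain C3=C4 double bond is cut. A stabilised Wittig reagent adds chain C2, C3 and the methyl group to aldehyde 10 with E geometry (enoate 11); reduction (12) and bromination follow.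

10 to triol 8. The aldehyde is the oxidised three-carbon arm of alcohol 9. In triol 8 the two primary hydroxyls are told apart by ring size: with the tertiary hydroxyl, the two-carbon arm closes a six-membered acetal and the three-carbon arm could only close a seven-membered one.

8 to cyclohexenyl acetate 6. C4 and chain C4 are reconnected as a ring double bond (retro-ozonolysis). This turns an acyclic triol with a remote quaternary centre into a simple ring.

6 to aldehyde 3. O1 is exchanged for a carbon: acetate 6 comes from methyl ketone 5 by Baeyer–Villiger oxidation with retention, and 5 comes from aldehyde 3 by methyl addition (alcohol 4) and oxidation.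

3 to buta-1,3-diene 1 and methacrolein 2. The cyclohexene is opened by a retro-Diels–Alder cut of the C2–C3 bond and of the bond between chain carbons 5 and 6. Forward, a chiral Lewis acid must choose one face of the dienophile; this is the only step that creates the C2 stereocentre.

21 to neryl acetate 14. The sulfone is made from alcohol 19 through sulfide 20. Ring A is opened at the C1'–C2' bond: hydroxy acetate 17 is the product of an epoxide-initiated radical cyclisation of epoxide 15, obtained from 14 by asymmetric epoxidation. The epoxide fixes C3', the Z alkene fixes C1' trans to it, and the exocyclic alkene is formed in the same step. A ring A precursor derived from a cyclic 1,3-dione would have its carbonyl at C1' and no handle at C6', and would need many more steps.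

## Alternatives that were turned down

Alternative 1: The trisubstituted alkene and the bond between chain carbons 4 and 5 are disconnected together. A ring A terminal alkyne A2 would undergo zirconium-catalysed syn-methylalumination, and the derived alkenyl aluminate would open the 2,2-disubstituted oxetane A3 at its O-bound methylene to give the open-chain tertiary alcohol A1. In its favour, syn-carbometalation gives the E geometry and the methyl group in one operation, the union is convergent, and A1 is only a ring closure and a deprotection away from the target. On convergence and on the number of steps after fragment union this plan is stronger than the chosen one. Against it, the key step creates no stereocentre and closes no ring. The C2 stereocentre has to be present already in A3, so the hardest problem of the target is moved into a fragment and not solved. Alkenyl aluminium species open oxetanes only after conversion to an ate complex and Lewis acid activation. Those conditions expose the aryl bromide of A3 to halogen–metal exchange. They also invite ionisation of the tertiary C–O bond of the oxetane, with attack at the wrong carbon or loss of configuration. A2 in turn needs ring A plus a two-carbon homologation. The chosen route takes more steps but creates C2 catalytically from two commodity chemicals, and its alkene geometry comes from a stabilised Wittig reaction that is no less reliable.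

Alternative 2: Ring A is disconnected at the C6'–C1' bond. A tin hydride would add its stannyl radical to the terminal alkyne of the acyclic silyloxy enynoate A5, the vinyl radical would close 6-exo onto the enoate β-carbon, and protodestannylation would give ester A4. In its favour, the exocyclic alkene is formed regiospecifically, and the ester arm already contains chain C1 and C2. On regiochemical purity of the alkene it is at least as strong as the cyclisation used here. Against it, the chain-bearing centre is set relative to the silyloxy centre through a chair-like transition state in which both groups sit equatorial. A4 is accordingly the (1R,3S), cis isomer, whereas the target needs the (1R,3R), trans arrangement, so the hindered carbinol between the gem-dimethyl group and a methylene would still have to be inverted. The step uses tin in stoichiometric amount and A5 is itself a multistep compound. Most importantly, the plan addresses only ring A and leaves C2 and the E alkene unsolved. The chosen route also closes ring A by a radical cyclisation, but at C1'–C2' from epoxide 15, where the Z alkene encodes the trans relationship, and it spends its key step on the remote quaternary centre.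

Alternative 3: The chroman is disconnected at C4–C4a by a retro dienone–phenol rearrangement. A boron Lewis acid would activate the spirocyclohexadienone A7, the ring methylene C4 would migrate from the spiro carbon to the neighbouring unsubstituted carbon, and the phenol A6 would form with the tetrahydrofuran enlarged to the dihydropyran. In its favour, the C2–O bond is already in place and is not broken, the phenol appears without a protecting group, and no transition metal is needed. For the chromanol alone this is shorter than the sequence used here. Against it, the two dienone termini differ: migration toward the methyl-bearing carbon gives a cation that cannot aromatise directly, and that carbon is the more stabilised one. The Lewis acid also meets a trisubstituted alkene a few atoms from the cationic ring and a tertiary ether that can ionise. A6 ends in a prenyl group, so its E-methyl would have to be oxidised in the presence of an oxidation-prone chromanol before ring A could be attached. The stereocentre of A7 has to be imported from elsewhere. The chosen route gives up this brevity. In return it selects the C2 configuration by the catalyst enantiomer, delivers the chain terminus directly as an aldehyde, and closes the ether at a position fixed by a halogen.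

Key step: step 1

Assumption (sense of induction in step 1): the oxazaborolidinium ion from (S)-α,α-diphenylprolinol is taken to give the (S)-aldehyde 3, following the formyl C–H···O binding model for 2-substituted acroleins. Both enantiomers of the prolinol are commercial, so an opposite sense would be corrected by using the (R)-catalyst with nothing else changed.

## Route

Step 1
Reactants: 1 buta-1,3-diene; 2 methacrolein
Product: 3 (1S)-1-methylcyclohex-3-ene-1-carbaldehyde
Conditions: (S)-1-(2-methylphenyl)-3,3-diphenyltetrahydro-1H,3H-pyrrolo[1,2-c][1,3,2]oxazaborole (10 mol%), Tf2NH (10 mol%), CH2Cl2, −78 °C; 2, then excess 1, −78 → −20 °C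
Reagents that add atoms: none
Why: Protonation of the oxazaborolidine nitrogen by Tf2NH gives a cationic boron Lewis acid that binds the formyl oxygen of 2 anti to the vinyl group, with the formyl C–H held against the ring oxygen, so the s-trans enal lies over one aryl group and only one face stays open. Butadiene in its s-cis form adds to that face in a concerted, asynchronous [4+2] cycloaddition; the closest known reaction type is the oxazaborolidinium-catalysed Diels–Alder reaction of 2-substituted acroleins with simple acyclic dienes. The cyclohexene ring closes by this intermolecular cycloaddition, and both new σ bonds (the later C2–C3 bond and the bond between chain carbons 5 and 6) form in the same step. The single new stereocentre, the quaternary carbon that becomes C2, is set by the catalyst alone through enantiofacial discrimination of the dienophile. No regio- or endo/exo selectivity is needed, because butadiene is symmetric and the carbons it delivers carry no substituents. Butadiene is a sluggish diene, so the triflimide-activated catalyst, an excess of diene and a slow warm-up are used, and the volatile product is carried on without exhaustive concentration.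

Step 2
Reactants: 3 (1S)-1-methylcyclohex-3-ene-1-carbaldehyde
Product: 4 1-[(1S)-1-methylcyclohex-3-en-1-yl]ethan-1-ol (both carbinol epimers)
Conditions: MeMgBr, Et2O, 0 °C; aq. NH4Cl
Reagents that add atoms: methylmagnesium bromide, C[Mg]Br
Why: Grignard 1,2-addition to an aldehyde that cannot enolise; the new carbinol centre forms without control and is erased in step 3.

Step 3
Reactants: 4 1-[(1S)-1-methylcyclohex-3-en-1-yl]ethan-1-ol
Product: 5 1-[(1S)-1-methylcyclohex-3-en-1-yl]ethan-1-one
Conditions: Dess–Martin periodinane, NaHCO3, CH2Cl2, 0 °C → rt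
Reagents that add atoms: none
Why: Dess–Martin oxidation of a hindered secondary alcohol under buffered conditions; the quaternary α-carbon cannot epimerise and the alkene is not touched.

Step 4
Reactants: 5 1-[(1S)-1-methylcyclohex-3-en-1-yl]ethan-1-one
Product: 6 (1S)-1-methylcyclohex-3-en-1-yl acetate
Conditions: Me3SiOOSiMe3, Me3SiOTf (cat.), CH2Cl2, −78 → −40 °C
Reagents that add atoms: bis(trimethylsilyl) peroxide, C[Si](C)(C)OO[Si](C)(C)C
Why: Baeyer–Villiger oxidation: the silyl peroxide adds to the Lewis-acid-activated ketone and the tertiary alkyl group migrates in preference to methyl with retention, so oxygen takes the place of the acetyl carbon on the same face. This peroxide is not an epoxidising agent, so the ring alkene survives.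

Step 5
Reactants: 6 (1S)-1-methylcyclohex-3-en-1-yl acetate
Product: 8 (3S)-3-methylhexane-1,3,6-triol, via diol monoacetate 7 (not isolated)
Conditions: O3, CH2Cl2/MeOH, −78 °C; NaBH4, −78 °C → rt; then NaOMe (cat.), MeOH, rt → 40 °C; acidic resin, evaporation
Reagents that add atoms: ozone, [O-][O+]=O
Why: Ozonolysis of the only alkene with borohydride reduction of the cleavage products gives the two primary alcohols; base-catalysed methanolysis, helped by acyl transfer to the neighbouring primary hydroxyl, removes the acetate. The stereocentre is not involved.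

Step 6
Reactants: 8 (3S)-3-methylhexane-1,3,6-triol
Product: 9 3-[(4S)-2,2,4-trimethyl-1,3-dioxan-4-yl]propan-1-ol
Conditions: Me2C(OMe)2, TsOH·H2O (cat.), acetone, rt; Et3N; brief wet MeOH/pyridinium p-toluenesulfonate wash
Reagents that add atoms: 2,2-dimethoxypropane, COC(C)(C)OC
Why: Acid-catalysed acetalisation under equilibrating conditions: the tertiary hydroxyl and the hydroxyl of the two-carbon arm close a six-membered 1,3-dioxane, whereas the three-carbon arm could only give a seven-membered acetal and so keeps its hydroxyl. Any mixed acetal on the primary hydroxyl is cleaved in the wash.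

Step 7
Reactants: 9 3-[(4S)-2,2,4-trimethyl-1,3-dioxan-4-yl]propan-1-ol
Product: 10 3-[(4S)-2,2,4-trimethyl-1,3-dioxan-4-yl]propanal
Conditions: Dess–Martin periodinane, NaHCO3, CH2Cl2, 0 °C → rt
Reagents that add atoms: none
Why: Dess–Martin oxidation of the primary alcohol to the aldehyde that becomes chain C4; the bicarbonate buffer protects the acetonide from the acetic acid set free.

Step 8
Reactants: 10 3-[(4S)-2,2,4-trimethyl-1,3-dioxan-4-yl]propanal
Product: 11 ethyl (2E)-2-methyl-5-[(4S)-2,2,4-trimethyl-1,3-dioxan-4-yl]pent-2-enoate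
Conditions: Ph3P=C(Me)CO2Et, CH2Cl2, rt → 40 °C
Reagents that add atoms: ethyl 2-(triphenylphosphoranylidene)propanoate, CCOC(=O)C(C)=P(c1ccccc1)(c1ccccc1)c1ccccc1
Why: Wittig olefination with a stabilised, α-branched ylide: reversible addition lets the ester settle trans to the alkyl chain, which gives the E trisubstituted alkene (chain C3=C4) with the methyl group in place.

Step 9
Reactants: 11 ethyl (2E)-2-methyl-5-[(4S)-2,2,4-trimethyl-1,3-dioxan-4-yl]pent-2-enoate
Product: 12 (2E)-2-methyl-5-[(4S)-2,2,4-trimethyl-1,3-dioxan-4-yl]pent-2-en-1-ol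
Conditions: i-Bu2AlH, CH2Cl2, −78 °C; aq. potassium sodium tartrate
Reagents that add atoms: none
Why: 1,2-Reduction of the enoate to the allylic alcohol by the aluminium hydride; alkene geometry and acetonide are untouched at low temperature.

Step 10
Reactants: 12 (2E)-2-methyl-5-[(4S)-2,2,4-trimethyl-1,3-dioxan-4-yl]pent-2-en-1-ol
Product: 13 (4S)-4-[(3E)-5-bromo-4-methylpent-3-en-1-yl]-2,2,4-trimethyl-1,3-dioxane
Conditions: CBr4, PPh3, 2,6-lutidine, CH2Cl2, −20 → 0 °C
Reagents that add atoms: tetrabromomethane, BrC(Br)(Br)Br
Why: Appel bromination: bromide displaces the alkoxyphosphonium group at the primary allylic carbon in an SN2 reaction without allylic transposition. The base scavenges traces of HBr that would open the acetonide.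

Step 11
Reactants: 14 neryl acetate, (2Z)-3,7-dimethylocta-2,6-dien-1-yl acetate
Product: 15 (2Z)-5-[(2R)-3,3-dimethyloxiran-2-yl]-3-methylpent-2-en-1-yl acetate
Conditions: 1,2:4,5-di-O-isopropylidene-β-D-erythro-2,3-hexodiulo-2,6-pyranose (30 mol%), KHSO5 (as 2KHSO5·KHSO4·K2SO4), K2CO3, Bu4NHSO4, MeCN/CH2(OMe)2/aq. Na2B4O7 buffer, 0 °C
Reagents that add atoms: potassium peroxymonosulfate, [K+].[O-]S(=O)(=O)OO
Why: Shi epoxidation: the chiral dioxirane formed from the ketone transfers oxygen through a spiro transition state to the electron-rich 6,7-alkene, whereas the 2,3-alkene is deactivated by the allylic acetate. The D-fructose-derived catalyst should give the (R)-epoxide, whose carbinol carbon becomes C3'.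

Step 12
Reactants: 15 (2Z)-5-[(2R)-3,3-dimethyloxiran-2-yl]-3-methylpent-2-en-1-yl acetate
Product: 17 [(1R,3R)-3-hydroxy-2,2-dimethyl-6-methylidenecyclohexyl]methyl acetate, via its trimethylsilyl ether 16 (not isolated)
Conditions: Cp2TiCl2 (20 mol%), Mn dust, Me3SiCl, 2,4,6-collidine, THF, rt; then 1 M HCl, THF, rt (brief)
Reagents that add atoms: none
Why: Radical cyclisation of an epoxy alkene mediated by trivalent titanium (Cp2TiCl formed from Cp2TiCl2 and Mn): homolytic opening at the tertiary epoxide carbon is followed by 6-endo attack of the tertiary radical on the less substituted alkene carbon through a chair with the titanoxy group equatorial. The Z geometry places the acetoxymethyl group axial, trans to oxygen, which sets C1' relative to C3'; the C3' configuration is that of the epoxide. Trapping of the new tertiary radical by titanium and β-hydride elimination towards the methyl group gives the exocyclic alkene.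

Step 13
Reactants: 17 [(1R,3R)-3-hydroxy-2,2-dimethyl-6-methylidenecyclohexyl]methyl acetate
Product: 18 [(1R,3R)-3-{[tert-butyl(dimethyl)silyl]oxy}-2,2-dimethyl-6-methylidenecyclohexyl]methyl acetate
Conditions: t-BuMe2SiOTf, 2,6-lutidine, CH2Cl2, 0 °C
Reagents that add atoms: tert-butyldimethylsilyl trifluoromethanesulfonate, CC(C)(C)[Si](C)(C)OS(=O)(=O)C(F)(F)F
Why: Silylation of the hindered secondary alcohol next to the gem-dimethyl carbon needs the reactive silyl triflate; the acetate and the alkene are inert to it.

Step 14
Reactants: 18 [(1R,3R)-3-{[tert-butyl(dimethyl)silyl]oxy}-2,2-dimethyl-6-methylidenecyclohexyl]methyl acetate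
Product: 19 [(1R,3R)-3-{[tert-butyl(dimethyl)silyl]oxy}-2,2-dimethyl-6-methylidenecyclohexyl]methanol
Conditions: K2CO3, MeOH, rt
Reagents that add atoms: none
Why: Base-catalysed methanolysis of the primary acetate; the silyl ether and the non-conjugated exocyclic alkene are stable to carbonate in methanol.

Step 15
Reactants: 19 [(1R,3R)-3-{[tert-butyl(dimethyl)silyl]oxy}-2,2-dimethyl-6-methylidenecyclohexyl]methanol
Product: 20 tert-butyl(dimethyl){[(1R,3R)-2,2-dimethyl-4-methylidene-3-[(phenylsulfanyl)methyl]cyclohexyl]oxy}silane
Conditions: PhSSPh, n-Bu3P, pyridine, rt → 50 °C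
Reagents that add atoms: diphenyl disulfide, c1ccc(SSc2ccccc2)cc1
Why: Hata-type thioetherification: the alcohol is activated as an alkoxyphosphonium ion and displaced by thiolate in an SN2 reaction at the β-branched primary carbon; no stereocentre takes part.

Step 16
Reactants: 20 tert-butyl(dimethyl){[(1R,3R)-2,2-dimethyl-4-methylidene-3-[(phenylsulfanyl)methyl]cyclohexyl]oxy}silane
Product: 21 {[(1R,3R)-3-[(benzenesulfonyl)methyl]-2,2-dimethyl-4-methylidenecyclohexyl]oxy}(tert-butyl)dimethylsilane
Conditions: H2O2 (30%), (NH4)6Mo7O24·4H2O (cat.), EtOH, 0 °C → rt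
Reagents that add atoms: hydrogen peroxide, OO
Why: Molybdate-catalysed peroxide oxidation takes the sulfide through the sulfoxide to the sulfone; the peroxomolybdate oxidises sulfur far faster than an unactivated 1,1-disubstituted alkene.

Step 17
Reactants: 21 {[(1R,3R)-3-[(benzenesulfonyl)methyl]-2,2-dimethyl-4-methylidenecyclohexyl]oxy}(tert-butyl)dimethylsilane; 13 (4S)-4-[(3E)-5-bromo-4-methylpent-3-en-1-yl]-2,2,4-trimethyl-1,3-dioxane
Product: 23 tert-butyl{[(1R,3R)-3-[(3E)-1-(benzenesulfonyl)-3-methyl-6-[(4S)-2,2,4-trimethyl-1,3-dioxan-4-yl]hex-3-en-1-yl]-2,2-dimethyl-4-methylidenecyclohexyl]oxy}dimethylsilane (both epimers at the sulfonyl carbon), via α-lithio sulfone 22 (not isolated)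
Conditions: n-BuLi, THF, −78 °C; DMPU; then 13, −78 → −20 °C
Reagents that add atoms: none
Why: Alkylation of an α-sulfonyl carbanion with a primary allylic bromide (SN2, no allylic transposition) forms the bond between chain C1 and C2 and joins the two halves. The new stereocentre at the sulfonyl carbon is uncontrolled and is removed in step 18.

Step 18
Reactants: 23 tert-butyl{[(1R,3R)-3-[(3E)-1-(benzenesulfonyl)-3-methyl-6-[(4S)-2,2,4-trimethyl-1,3-dioxan-4-yl]hex-3-en-1-yl]-2,2-dimethyl-4-methylidenecyclohexyl]oxy}dimethylsilane
Product: 24 tert-butyl{[(1R,3R)-2,2-dimethyl-3-[(3E)-3-methyl-6-[(4S)-2,2,4-trimethyl-1,3-dioxan-4-yl]hex-3-en-1-yl]-4-methylidenecyclohexyl]oxy}dimethylsilane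
Conditions: Na/Hg (6% Na), Na2HPO4, MeOH/THF, −20 °C
Reagents that add atoms: none
Why: Reductive desulfonylation by electron transfer from sodium amalgam, with buffered methanol as the proton source. The sulfone is homoallylic to both alkenes, so C–S cleavage should not move either double bond.

Step 19
Reactants: 24 tert-butyl{[(1R,3R)-2,2-dimethyl-3-[(3E)-3-methyl-6-[(4S)-2,2,4-trimethyl-1,3-dioxan-4-yl]hex-3-en-1-yl]-4-methylidenecyclohexyl]oxy}dimethylsilane
Product: 25 (3S,6E)-9-[(1R,3R)-3-{[tert-butyl(dimethyl)silyl]oxy}-2,2-dimethyl-6-methylidenecyclohexyl]-3,7-dimethylnon-6-ene-1,3-diol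
Conditions: pyridinium p-toluenesulfonate, MeOH, rt
Reagents that add atoms: none
Why: Acid-catalysed transacetalisation in methanol opens the strained acetonide; the hindered secondary silyl ether and both alkenes tolerate the weak pyridinium acid.

Step 20
Reactants: 25 (3S,6E)-9-[(1R,3R)-3-{[tert-butyl(dimethyl)silyl]oxy}-2,2-dimethyl-6-methylidenecyclohexyl]-3,7-dimethylnon-6-ene-1,3-diol
Product: 26 (3S,6E)-9-[(1R,3R)-3-{[tert-butyl(dimethyl)silyl]oxy}-2,2-dimethyl-6-methylidenecyclohexyl]-1-iodo-3,7-dimethylnon-6-en-3-ol
Conditions: I2, PPh3, imidazole, CH2Cl2, 0 °C → rt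
Reagents that add atoms: iodine, II
Why: Appel-type iodination: only the primary hydroxyl forms the alkoxyphosphonium ion that iodide displaces; the tertiary hydroxyl is too hindered to react under these conditions.

Step 21
Reactants: 26 (3S,6E)-9-[(1R,3R)-3-{[tert-butyl(dimethyl)silyl]oxy}-2,2-dimethyl-6-methylidenecyclohexyl]-1-iodo-3,7-dimethylnon-6-en-3-ol
Product: 27 tert-butyl{[(1R,3R)-3-[(3E,7S)-9-iodo-3,7-dimethyl-7-[(trimethylsilyl)oxy]non-3-en-1-yl]-2,2-dimethyl-4-methylidenecyclohexyl]oxy}dimethylsilane
Conditions: Me3SiOTf, 2,6-lutidine, CH2Cl2, −78 °C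
Reagents that add atoms: trimethylsilyl trifluoromethanesulfonate, C[Si](C)(C)OS(=O)(=O)C(F)(F)F
Why: Silylation of the tertiary alcohol with the silyl triflate removes the only acidic proton before the organozinc reagent is made.

Step 22
Reactants: 28 4-amino-3-methylphenol
Product: 29 2-methyl-4-{[tri(propan-2-yl)silyl]oxy}aniline
Conditions: i-Pr3SiCl, imidazole, DMF, rt
Reagents that add atoms: chlorotri(propan-2-yl)silane, CC(C)[Si](Cl)(C(C)C)C(C)C
Why: Silylation takes place at the phenol oxygen rather than at the aniline nitrogen and gives a fluoride-labile aryl ether that is robust enough for the later steps.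

Step 23
Reactants: 29 2-methyl-4-{[tri(propan-2-yl)silyl]oxy}aniline
Product: 30 2-iodo-6-methyl-4-{[tri(propan-2-yl)silyl]oxy}aniline
Conditions: N-iodosuccinimide, MeCN, 0 °C
Reagents that add atoms: N-iodosuccinimide, O=C1CCC(=O)N1I
Why: Electrophilic aromatic iodination directed by the amino group: its para position is blocked by oxygen and one ortho position by methyl, so iodine enters the free ortho position, the later C4a.

Step 24
Reactants: 30 2-iodo-6-methyl-4-{[tri(propan-2-yl)silyl]oxy}aniline
Product: 31 (4-bromo-3-iodo-5-methylphenoxy)tri(propan-2-yl)silane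
Conditions: t-BuONO, CuBr2, MeCN, 0 °C → rt
Reagents that add atoms: copper dibromide, Br[Cu]Br
Why: Sandmeyer bromination in one pot: diazotisation by the alkyl nitrite and copper-mediated radical replacement of nitrogen put bromine on the later C8a, between methyl and iodine.

Step 25
Reactants: 27 tert-butyl{[(1R,3R)-3-[(3E,7S)-9-iodo-3,7-dimethyl-7-[(trimethylsilyl)oxy]non-3-en-1-yl]-2,2-dimethyl-4-methylidenecyclohexyl]oxy}dimethylsilane; 31 (4-bromo-3-iodo-5-methylphenoxy)tri(propan-2-yl)silane
Product: 34 (3S,6E)-1-(2-bromo-3-methyl-5-{[tri(propan-2-yl)silyl]oxy}phenyl)-9-[(1R,3R)-3-{[tert-butyl(dimethyl)silyl]oxy}-2,2-dimethyl-6-methylidenecyclohexyl]-3,7-dimethylnon-6-en-3-ol, via alkylzinc iodide 32 (not isolated), via trimethylsilyl-protected coupling product 33 (not isolated)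
Conditions: Zn dust (activated), LiCl, THF, 40 °C; decant from Zn; 31 (1.3 equiv), PdCl2(dppf) (5 mol%), THF, rt → 40 °C; then citric acid, MeOH, rt
Reagents that add atoms: none
Why: Negishi coupling: zinc inserts into the primary C–I bond, and zerovalent palladium adds oxidatively to the aryl C–I bond much faster than to the C–Br bond flanked by two ortho substituents, so only the C4–C4a bond forms. The bidentate ferrocenyl diphosphine suppresses β-hydride elimination, and mild acid then removes the tertiary trimethylsilyl ether while the two bulkier silyl ethers stay.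

Step 26
Reactants: 34 (3S,6E)-1-(2-bromo-3-methyl-5-{[tri(propan-2-yl)silyl]oxy}phenyl)-9-[(1R,3R)-3-{[tert-butyl(dimethyl)silyl]oxy}-2,2-dimethyl-6-methylidenecyclohexyl]-3,7-dimethylnon-6-en-3-ol
Product: 35 tert-butyl{[(1R,3R)-3-[(3E)-6-[(2S)-2,8-dimethyl-6-{[tri(propan-2-yl)silyl]oxy}-3,4-dihydro-2H-chromen-2-yl]-3-methylhex-3-en-1-yl]-2,2-dimethyl-4-methylidenecyclohexyl]oxy}dimethylsilane
Conditions: Pd(OAc)2 (5 mol%), rac-2-(di-tert-butylphosphino)-1,1'-binaphthyl (6 mol%), Cs2CO3, toluene, 80 °C
Reagents that add atoms: none
Why: Intramolecular palladium-catalysed aryl ether formation (Buchwald–Hartwig etherification): oxidative addition to C–Br, binding of the tertiary alkoxide (which has no hydrogen on the carbinol carbon for β-hydride elimination) and reductive elimination promoted by the bulky phosphine close the six-membered ring at O1–C8a. The C2–O bond is not broken, so C2 keeps its configuration.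

Step 27
Reactants: 35 tert-butyl{[(1R,3R)-3-[(3E)-6-[(2S)-2,8-dimethyl-6-{[tri(propan-2-yl)silyl]oxy}-3,4-dihydro-2H-chromen-2-yl]-3-methylhex-3-en-1-yl]-2,2-dimethyl-4-methylidenecyclohexyl]oxy}dimethylsilane
Product: 36 (2S)-2-[(3E)-6-[(1R,3R)-3-hydroxy-2,2-dimethyl-6-methylidenecyclohexyl]-4-methylhex-3-en-1-yl]-2,8-dimethyl-3,4-dihydro-2H-chromen-6-ol
Conditions: Bu4NF, THF (degassed), rt → 50 °C; aq. NH4Cl
Reagents that add atoms: none
Why: Fluoride cleaves the aryl silyl ether and, on warming, the hindered secondary silyl ether; nothing else in the molecule reacts with fluoride. Air is excluded because the chromanol is prone to oxidation.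

## Compound list

1 | buta-1,3-diene | C=CC=C | starting material
2 | methacrolein (2-methylprop-2-enal) | C=C(C)C=O | starting material
3 | (1S)-1-methylcyclohex-3-ene-1-carbaldehyde | O=C[C@]1(C)CC=CCC1 | intermediate
4 | 1-[(1S)-1-methylcyclohex-3-en-1-yl]ethan-1-ol (both carbinol epimers) | CC(O)[C@]1(C)CC=CCC1 | intermediate
5 | 1-[(1S)-1-methylcyclohex-3-en-1-yl]ethan-1-one | CC(=O)[C@]1(C)CC=CCC1 | intermediate
6 | (1S)-1-methylcyclohex-3-en-1-yl acetate | CC(=O)O[C@]1(C)CC=CCC1 | intermediate
7 | (3S)-1,6-dihydroxy-3-methylhexan-3-yl acetate | CC(=O)O[C@](CCCO)(C)CCO | intermediate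
8 | (3S)-3-methylhexane-1,3,6-triol | OCCC[C@@](O)(C)CCO | intermediate
9 | 3-[(4S)-2,2,4-trimethyl-1,3-dioxan-4-yl]propan-1-ol | OCCC[C@@]1(C)CCOC(C)(C)O1 | intermediate
10 | 3-[(4S)-2,2,4-trimethyl-1,3-dioxan-4-yl]propanal | O=CCC[C@@]1(C)CCOC(C)(C)O1 | intermediate
11 | ethyl (2E)-2-methyl-5-[(4S)-2,2,4-trimethyl-1,3-dioxan-4-yl]pent-2-enoate | CCOC(=O)/C(C)=C/CC[C@@]1(C)CCOC(C)(C)O1 | intermediate
12 | (2E)-2-methyl-5-[(4S)-2,2,4-trimethyl-1,3-dioxan-4-yl]pent-2-en-1-ol | OC/C(C)=C/CC[C@@]1(C)CCOC(C)(C)O1 | intermediate
13 | (4S)-4-[(3E)-5-bromo-4-methylpent-3-en-1-yl]-2,2,4-trimethyl-1,3-dioxane | BrC/C(C)=C/CC[C@@]1(C)CCOC(C)(C)O1 | intermediate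
14 | neryl acetate, (2Z)-3,7-dimethylocta-2,6-dien-1-yl acetate | CC(C)=CCC/C(C)=C\COC(C)=O | starting material
15 | (2Z)-5-[(2R)-3,3-dimethyloxiran-2-yl]-3-methylpent-2-en-1-yl acetate | CC(=O)OC/C=C(C)\CC[C@H]1OC1(C)C | intermediate
16 | [(1R,3R)-2,2-dimethyl-6-methylidene-3-[(trimethylsilyl)oxy]cyclohexyl]methyl acetate | C=C1CC[C@@H](O[Si](C)(C)C)C(C)(C)[C@@H]1COC(C)=O | intermediate
17 | [(1R,3R)-3-hydroxy-2,2-dimethyl-6-methylidenecyclohexyl]methyl acetate | C=C1CC[C@@H](O)C(C)(C)[C@@H]1COC(C)=O | intermediate
18 | [(1R,3R)-3-{[tert-butyl(dimethyl)silyl]oxy}-2,2-dimethyl-6-methylidenecyclohexyl]methyl acetate | C=C1CC[C@@H](O[Si](C)(C)C(C)(C)C)C(C)(C)[C@@H]1COC(C)=O | intermediate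
19 | [(1R,3R)-3-{[tert-butyl(dimethyl)silyl]oxy}-2,2-dimethyl-6-methylidenecyclohexyl]methanol | C=C1CC[C@@H](O[Si](C)(C)C(C)(C)C)C(C)(C)[C@@H]1CO | intermediate
20 | tert-butyl(dimethyl){[(1R,3R)-2,2-dimethyl-4-methylidene-3-[(phenylsulfanyl)methyl]cyclohexyl]oxy}silane | C=C1CC[C@@H](O[Si](C)(C)C(C)(C)C)C(C)(C)[C@@H]1CSc1ccccc1 | intermediate
21 | {[(1R,3R)-3-[(benzenesulfonyl)methyl]-2,2-dimethyl-4-methylidenecyclohexyl]oxy}(tert-butyl)dimethylsilane | C=C1CC[C@@H](O[Si](C)(C)C(C)(C)C)C(C)(C)[C@@H]1CS(=O)(=O)c1ccccc1 | intermediate
22 | [(benzenesulfonyl){(1R,3R)-3-{[tert-butyl(dimethyl)silyl]oxy}-2,2-dimethyl-6-methylidenecyclohexyl}methyl]lithium | C=C1CC[C@@H](O[Si](C)(C)C(C)(C)C)C(C)(C)[C@@H]1C([Li])S(=O)(=O)c1ccccc1 | intermediate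
23 | tert-butyl{[(1R,3R)-3-[(3E)-1-(benzenesulfonyl)-3-methyl-6-[(4S)-2,2,4-trimethyl-1,3-dioxan-4-yl]hex-3-en-1-yl]-2,2-dimethyl-4-methylidenecyclohexyl]oxy}dimethylsilane (both epimers at the sulfonyl carbon) | C=C1CC[C@@H](O[Si](C)(C)C(C)(C)C)C(C)(C)[C@@H]1C(C/C(C)=C/CC[C@@]2(C)CCOC(C)(C)O2)S(=O)(=O)c1ccccc1 | intermediate
24 | tert-butyl{[(1R,3R)-2,2-dimethyl-3-[(3E)-3-methyl-6-[(4S)-2,2,4-trimethyl-1,3-dioxan-4-yl]hex-3-en-1-yl]-4-methylidenecyclohexyl]oxy}dimethylsilane | C=C1CC[C@@H](O[Si](C)(C)C(C)(C)C)C(C)(C)[C@@H]1CC/C(C)=C/CC[C@@]1(C)CCOC(C)(C)O1 | intermediate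
25 | (3S,6E)-9-[(1R,3R)-3-{[tert-butyl(dimethyl)silyl]oxy}-2,2-dimethyl-6-methylidenecyclohexyl]-3,7-dimethylnon-6-ene-1,3-diol | C=C1CC[C@@H](O[Si](C)(C)C(C)(C)C)C(C)(C)[C@@H]1CC/C(C)=C/CC[C@@](O)(C)CCO | intermediate
26 | (3S,6E)-9-[(1R,3R)-3-{[tert-butyl(dimethyl)silyl]oxy}-2,2-dimethyl-6-methylidenecyclohexyl]-1-iodo-3,7-dimethylnon-6-en-3-ol | C=C1CC[C@@H](O[Si](C)(C)C(C)(C)C)C(C)(C)[C@@H]1CC/C(C)=C/CC[C@@](O)(C)CCI | intermediate
27 | tert-butyl{[(1R,3R)-3-[(3E,7S)-9-iodo-3,7-dimethyl-7-[(trimethylsilyl)oxy]non-3-en-1-yl]-2,2-dimethyl-4-methylidenecyclohexyl]oxy}dimethylsilane | C=C1CC[C@@H](O[Si](C)(C)C(C)(C)C)C(C)(C)[C@@H]1CC/C(C)=C/CC[C@@](O[Si](C)(C)C)(C)CCI | intermediate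
28 | 4-amino-3-methylphenol | Cc1cc(O)ccc1N | starting material
29 | 2-methyl-4-{[tri(propan-2-yl)silyl]oxy}aniline | Cc1cc(O[Si](C(C)C)(C(C)C)C(C)C)ccc1N | intermediate
30 | 2-iodo-6-methyl-4-{[tri(propan-2-yl)silyl]oxy}aniline | Cc1cc(O[Si](C(C)C)(C(C)C)C(C)C)cc(I)c1N | intermediate
31 | (4-bromo-3-iodo-5-methylphenoxy)tri(propan-2-yl)silane | Cc1cc(O[Si](C(C)C)(C(C)C)C(C)C)cc(I)c1Br | intermediate
32 | {(3S,6E)-9-[(1R,3R)-3-{[tert-butyl(dimethyl)silyl]oxy}-2,2-dimethyl-6-methylidenecyclohexyl]-3,7-dimethyl-3-[(trimethylsilyl)oxy]non-6-en-1-yl}(iodo)zinc | C=C1CC[C@@H](O[Si](C)(C)C(C)(C)C)C(C)(C)[C@@H]1CC/C(C)=C/CC[C@@](O[Si](C)(C)C)(C)CC[Zn]I | intermediate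
33 | {[(3S,6E)-1-(2-bromo-3-methyl-5-{[tri(propan-2-yl)silyl]oxy}phenyl)-9-[(1R,3R)-3-{[tert-butyl(dimethyl)silyl]oxy}-2,2-dimethyl-6-methylidenecyclohexyl]-3,7-dimethylnon-6-en-3-yl]oxy}(trimethyl)silane | C=C1CC[C@@H](O[Si](C)(C)C(C)(C)C)C(C)(C)[C@@H]1CC/C(C)=C/CC[C@@](O[Si](C)(C)C)(C)CCc1cc(O[Si](C(C)C)(C(C)C)C(C)C)cc(C)c1Br | intermediate
34 | (3S,6E)-1-(2-bromo-3-methyl-5-{[tri(propan-2-yl)silyl]oxy}phenyl)-9-[(1R,3R)-3-{[tert-butyl(dimethyl)silyl]oxy}-2,2-dimethyl-6-methylidenecyclohexyl]-3,7-dimethylnon-6-en-3-ol | C=C1CC[C@@H](O[Si](C)(C)C(C)(C)C)C(C)(C)[C@@H]1CC/C(C)=C/CC[C@@](O)(C)CCc1cc(O[Si](C(C)C)(C(C)C)C(C)C)cc(C)c1Br | intermediate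
35 | tert-butyl{[(1R,3R)-3-[(3E)-6-[(2S)-2,8-dimethyl-6-{[tri(propan-2-yl)silyl]oxy}-3,4-dihydro-2H-chromen-2-yl]-3-methylhex-3-en-1-yl]-2,2-dimethyl-4-methylidenecyclohexyl]oxy}dimethylsilane | C=C1CC[C@@H](O[Si](C)(C)C(C)(C)C)C(C)(C)[C@@H]1CC/C(C)=C/CC[C@@]1(C)CCc2cc(O[Si](C(C)C)(C(C)C)C(C)C)cc(C)c2O1 | intermediate
36 | (2S)-2-[(3E)-6-[(1R,3R)-3-hydroxy-2,2-dimethyl-6-methylidenecyclohexyl]-4-methylhex-3-en-1-yl]-2,8-dimethyl-3,4-dihydro-2H-chromen-6-ol | C=C1CC[C@@H](O)C(C)(C)[C@@H]1CC/C(C)=C/CC[C@@]1(C)CCc2cc(O)cc(C)c2O1 | target

## Step count and least certain steps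

Total: 27 steps. Longest linear sequence: 18 steps (steps 1–10, 17–21, 25–27). The ring A branch has 6 steps (11–16) and the arene branch 3 steps (22–24).

Step 1 (key step). The most likely failure is poor turnover with the unreactive diene, with polymerisation of 2 or loss of catalyst on warming, or incomplete facial discrimination at the temperature that butadiene needs. The fallback keeps the cyclohexene logic but separates ring formation from stereocontrol. Heating 1 with methacrylic acid F1 should give racemic 1-methylcyclohex-3-ene-1-carboxylic acid F2. This would be resolved by crystallisation as the 1-phenylethylammonium (1S)-1-methylcyclohex-3-ene-1-carboxylate salt F3 (the amine is used as the enantiomer that makes this salt the less soluble one). Acidification gives (1S)-1-methylcyclohex-3-ene-1-carboxylic acid F4, and two equivalents of MeLi in Et2O convert it directly into ketone 5, where the route resumes.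

Step 12. Diastereocontrol may be incomplete (a boat-like closure, or equilibration of the radical conformers before attack), and the hindered Z alkene may slow the cyclisation so that simple reduction of the radical competes. The fallback uses the E series and inverts C3' afterwards. It starts, in place of 14, from geranyl acetate F5. Epoxidation with the enantiomeric ketone catalyst (made from L-sorbose) gives (2E)-5-[(2S)-3,3-dimethyloxiran-2-yl]-3-methylpent-2-en-1-yl acetate F6. The titanium conditions of step 12 then give, through the silyl ether [(1R,3S)-2,2-dimethyl-6-methylidene-3-[(trimethylsilyl)oxy]cyclohexyl]methyl acetate F7, the cis alcohol [(1R,3S)-3-hydroxy-2,2-dimethyl-6-methylidenecyclohexyl]methyl acetate F8, with both substituents equatorial as the E alkene dictates. Dess–Martin oxidation gives [(1R)-2,2-dimethyl-6-methylidene-3-oxocyclohexyl]methyl acetate F9. Reduction with LiBH(s-Bu)3 at −78 °C from the equatorial direction should give the axial alcohol, which is 17.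

Step 6. Acetalisation may give incomplete regiocontrol (the seven-membered acetal or open mixed acetals), and the strained 2,2,4,4-substituted dioxane may be lost on handling. The fallback differentiates the arms by lactone ring size instead. From 6, oxidative cleavage (RuCl3 cat., NaIO4) gives (3S)-3-(acetyloxy)-3-methylhexanedioic acid F10. Saponification and acidification close the only possible γ-lactone to give 2-[(2S)-2-methyl-5-oxooxolan-2-yl]acetic acid F11. BH3·SMe2 reduces the free acid selectively to (5S)-5-(2-hydroxyethyl)-5-methyloxolan-2-one F12. i-Bu2AlH at −78 °C gives the lactol (5S)-5-(2-hydroxyethyl)-5-methyloxolan-2-ol F13. The ylide of step 8 opens it to ethyl (2E,6S)-6,8-dihydroxy-2,6-dimethyloct-2-enoate F14. This compound contains only one diol, so acetalisation with 2,2-dimethoxypropane leads without ambiguity to 11.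

Step 4. The Lewis acid may ionise the tertiary acetate as it forms (elimination, loss of configuration), or migration may be too slow at the low temperature that the peroxide needs. The fallback accepts epoxidation and does not try to avoid it. From 5, excess m-chloroperoxybenzoic acid (NaHCO3 buffer) epoxidises the alkene and effects the Baeyer–Villiger oxidation, giving (3S)-3-methyl-7-oxabicyclo[4.1.0]heptan-3-yl acetate F15 (epoxide epimers). H5IO6 in aqueous THF cleaves the epoxide to (3S)-3-methyl-1,6-dioxohexan-3-yl acetate F16, and NaBH4 reduces this to 7, which the methanolysis of step 5 takes to 8.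

Step 26. Oxidative addition at the electron-rich C–Br bond flanked by two ortho substituents may be slow, so that reduction of the C–Br bond or no ring closure results. The fallback changes metal and halide to a copper-mediated Ullmann closure. From 34, halogen exchange (CuI cat., NaI, trans-N,N'-dimethylcyclohexane-1,2-diamine, dioxane, 110 °C) gives the aryl iodide (3S,6E)-9-[(1R,3R)-3-{[tert-butyl(dimethyl)silyl]oxy}-2,2-dimethyl-6-methylidenecyclohexyl]-1-(2-iodo-3-methyl-5-{[tri(propan-2-yl)silyl]oxy}phenyl)-3,7-dimethylnon-6-en-3-ol F17. CuI with 3,4,7,8-tetramethyl-1,10-phenanthroline and Cs2CO3 in toluene at 110 °C then closes the ether to 35. The C2–O bond again stays intact.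

## Further compounds

F1 | step 1 | methacrylic acid | C=C(C)C(O)=O
F2 | step 1 | racemic 1-methylcyclohex-3-ene-1-carboxylic acid | CC1(CC=CCC1)C(O)=O
F3 | step 1 | 1-phenylethylammonium (1S)-1-methylcyclohex-3-ene-1-carboxylate (hand of the amine not drawn) | CC([NH3+])c1ccccc1.[O-]C(=O)[C@]1(C)CC=CCC1
F4 | step 1 | (1S)-1-methylcyclohex-3-ene-1-carboxylic acid | OC(=O)[C@]1(C)CC=CCC1
F5 | step 12 | geranyl acetate, (2E)-3,7-dimethylocta-2,6-dien-1-yl acetate | CC(C)=CCC/C(C)=C/COC(C)=O
F6 | step 12 | (2E)-5-[(2S)-3,3-dimethyloxiran-2-yl]-3-methylpent-2-en-1-yl acetate | CC(=O)OC/C=C(C)/CC[C@@H]1OC1(C)C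
F7 | step 12 | [(1R,3S)-2,2-dimethyl-6-methylidene-3-[(trimethylsilyl)oxy]cyclohexyl]methyl acetate | C=C1CC[C@H](O[Si](C)(C)C)C(C)(C)[C@@H]1COC(C)=O
F8 | step 12 | [(1R,3S)-3-hydroxy-2,2-dimethyl-6-methylidenecyclohexyl]methyl acetate | C=C1CC[C@H](O)C(C)(C)[C@@H]1COC(C)=O
F9 | step 12 | [(1R)-2,2-dimethyl-6-methylidene-3-oxocyclohexyl]methyl acetate | C=C1CCC(=O)C(C)(C)[C@@H]1COC(C)=O
F10 | step 6 | (3S)-3-(acetyloxy)-3-methylhexanedioic acid | CC(=O)O[C@](CCC(O)=O)(C)CC(O)=O
F11 | step 6 | 2-[(2S)-2-methyl-5-oxooxolan-2-yl]acetic acid | O=C1CC[C@@](C)(CC(O)=O)O1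
F12 | step 6 | (5S)-5-(2-hydroxyethyl)-5-methyloxolan-2-one | O=C1CC[C@@](C)(CCO)O1
F13 | step 6 | (5S)-5-(2-hydroxyethyl)-5-methyloxolan-2-ol (both anomers) | OC1CC[C@@](C)(CCO)O1
F14 | step 6 | ethyl (2E,6S)-6,8-dihydroxy-2,6-dimethyloct-2-enoate | CCOC(=O)/C(C)=C/CC[C@@](O)(C)CCO
F15 | step 4 | (3S)-3-methyl-7-oxabicyclo[4.1.0]heptan-3-yl acetate (epoxide epimers) | CC(=O)O[C@]1(C)CC2OC2CC1
F16 | step 4 | (3S)-3-methyl-1,6-dioxohexan-3-yl acetate | CC(=O)O[C@](CCC=O)(C)CC=O
F17 | step 26 | (3S,6E)-9-[(1R,3R)-3-{[tert-butyl(dimethyl)silyl]oxy}-2,2-dimethyl-6-methylidenecyclohexyl]-1-(2-iodo-3-methyl-5-{[tri(propan-2-yl)silyl]oxy}phenyl)-3,7-dimethylnon-6-en-3-ol | C=C1CC[C@@H](O[Si](C)(C)C(C)(C)C)C(C)(C)[C@@H]1CC/C(C)=C/CC[C@@](O)(C)CCc1cc(O[Si](C(C)C)(C(C)C)C(C)C)cc(C)c1I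
A1 | alternative 1 | (3S,6E)-1-(2-bromo-5-methoxy-3-methylphenyl)-9-[(1R,3R)-3-{[tert-butyl(dimethyl)silyl]oxy}-2,2-dimethyl-6-methylidenecyclohexyl]-3,7-dimethylnon-6-en-3-ol | C=C1CC[C@@H](O[Si](C)(C)C(C)(C)C)C(C)(C)[C@@H]1CC/C(C)=C/CC[C@](C)(O)CCc1cc(OC)cc(C)c1Br
A2 | alternative 1 | tert-butyl{[(1R,3R)-3-(but-3-yn-1-yl)-2,2-dimethyl-4-methylidenecyclohexyl]oxy}dimethylsilane | C=C1CC[C@@H](O[Si](C)(C)C(C)(C)C)C(C)(C)[C@@H]1CCC#C
A3 | alternative 1 | (2R)-2-[2-(2-bromo-5-methoxy-3-methylphenyl)ethyl]-2-methyloxetane | C[C@@]1(CCc2cc(OC)cc(C)c2Br)CCO1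
A4 | alternative 2 | ethyl 2-[(1R,3S)-3-{[tert-butyl(dimethyl)silyl]oxy}-2,2-dimethyl-6-methylidenecyclohexyl]acetate | C=C1CC[C@H](O[Si](C)(C)C(C)(C)C)C(C)(C)[C@@H]1CC(=O)OCC
A5 | alternative 2 | ethyl (2E,5S)-5-{[tert-butyl(dimethyl)silyl]oxy}-4,4-dimethylnon-2-en-8-ynoate | C#CCC[C@H](O[Si](C)(C)C(C)(C)C)C(C)(C)/C=C/C(=O)OCC
A6 | alternative 3 | (2S)-2,8-dimethyl-2-(4-methylpent-3-en-1-yl)-3,4-dihydro-2H-chromen-6-ol | CC(C)=CCC[C@@]1(C)CCc2cc(O)cc(C)c2O1
A7 | alternative 3 | (2S)-2,6-dimethyl-2-(4-methylpent-3-en-1-yl)-1-oxaspiro[4.5]deca-6,9-dien-8-one (spiro centre unspecified) | CC(C)=CCC[C@@]1(C)CCC2(O1)C=CC(=O)C=C2C
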